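## Analysis of the target

CNP0251711.1 is a germacranolide: a ten-membered carbocycle (C1–C10) fused at C6/C7 to a butenolide (O6–C12(=O)–C11=C7). It carries trans, trisubstituted epoxides at C1–C10 and C4–C5 (methyls on C10 and C4), a tigloyl ester on C8 and an acetoxymethyl group (C13) on C11. The six stereocentres are 1R,10R and 4R,5R (the two epoxides), 6S (lactone O–CH) and 8S (ester O–CH). C5 and C6 are vicinal, C6 and C8 flank the tetrasubstituted C7=C11 alkene, and no rigid element links the two epoxides to each other. The compound is fragile: the C13 acetate is a vinylogous leaving group of the lactone, H6 is the acidic γ-hydrogen of the butenolide and sits β to an epoxide C–O bond, and epoxides in a ten-membered ring undergo acid-triggered transannular reactions. The difficulty is therefore to build a medium ring with controlled configuration at C4, C5, C6 and C8 before any of these groups exists. The structural feature used is transannular: C5 and C10 face each other across the ring, C5 bears oxygen and C1–C10 is at the alkene oxidation level. A C5 ketone with an E C1=C10 alkene is what remains when the C5–C10 bond of a trans-decalin C5-ol C1-sulfonate is cleaved, so the ring can be taken from a bicycle in which C4, C5, C6 and C8 are set by cyclohexane rules.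

## Retrosynthetic reasoning

**C1–C10 epoxide (29 ⇒ 28).** The two C–O bonds are cut last, back to the E alkene. The isolated trisubstituted alkene is the only electron-rich π bond in 28, and removing it at the very end takes the acid-sensitive epoxide/alkene pair out of the molecule. The forward reaction must attack the outer face of the alkene.

**Ester C–O bonds at C13 and C8 (28 ⇒ 27 ⇒ 26 ⇒ 24).** The acetate is the most labile group, so it is installed after the tiglate. Until then C13 is an ether, which is a poor leaving group, and the amine bases of the C8 esterification with 25 cannot start a vinylogous elimination.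

**Lactone carbonyl (24 ⇒ 22 ⇒ 21).** C12 is taken back to a primary alcohol, and the lactone to a C6/C12 diol. This requires the two hydroxymethyl groups on C11 to be different from the start: C13 is carried as a 4-methoxybenzyl ether, while O6, O8 and O12 carry silyl groups that come off together.

**C4–C5 epoxide (21 ⇒ 19 ⇒ 18).** Only the C5–O bond is cut. The C4 oxygen is kept and displaces a C5 sulfonate with inversion, and the C5 alcohol comes from a C5 ketone. This is placed before the lactone exists, because alkoxide next to a butenolide γ-hydrogen would cause elimination.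

**Ring (18 ⇒ 17).** The C5–C10 bond is reconnected. The ten-membered ketone 18 becomes the trans-decalin 17 with a free tertiary C5–OH and an equatorial C1 mesylate, and the forward step is a Grob fragmentation. Two design points follow from the decalin geometry:
- O4 is left unprotected. A cyclic ketal across O4/O6 would need its axial acetal methyl syn-axial to the C4 methyl, and the cis-vicinal pairs O4/O5 or O5/O6 would ketalise instead and block the hydroxyl that must fragment.
- The free C4–OH is later used as the chelating group for the C5 reduction and as the nucleophile for the epoxide.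

**Allylic diol and butenolide (17 ⇒ 16 ⇒ 15 ⇒ 14 ⇒ 9 + 13).** On the decalin, the C7=C11 alkene is made by an intramolecular olefination of an O6-tethered phosphonate onto the C7 ketone. The tether fixes the alkene geometry and decides that C12, not C13, is bonded to O6. The lactone 15 would not survive alkoxide, so it is reduced to the diol for the fragmentation and re-oxidised afterwards. Acid 13 comes from 10 and 11.

**C5–O and C6–O (9 ⇒ 7).** Both bonds are cut at once, back to the C5=C6 enone. cis-Dihydroxylation from the α face, anti to the angular methyl, gives the all-cis 4,5,6-triol.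

**C8–O and C1–O sulfonate (7 ⇒ 6 ⇒ 5).** C8 is α′ to the enone carbonyl and is oxygenated there. The mesylate is put on C1 when it is the only secondary hydroxyl.

**C4 carbinol (5 ⇒ 4 ⇒ 3 ⇒ 2 ⇒ 1).** A methyl nucleophile adding to a C4 carbonyl would enter from the α face, anti to the angular methyl, and give the wrong C4 epimer. The roles are therefore reversed: C15 is introduced as an exocyclic methylene at the γ-carbon of the enone of 1, oxygen is delivered to its α face, and hydride converts C15 to the methyl. Ketone 1 supplies the C10 stereocentre and the oxygens at C1 and C7.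

## Alternatives that were turned down

**Alternative 1: singlet-oxygen cycloaddition to install C8–O and C13–O.**
- Disconnection: the C8–O and C13–O bonds are removed together through the O–O bridged 1,2-dioxine A1, back to the diepoxy lactone diene A2. In A2 an exocyclic C11=C13 methylene and a ring C7=C8 alkene are held s-cis by the lactone.
- Forward key step: sensitised photo-oxygenation. Singlet oxygen adds across C8 and C13 in a [4+2] sense and the remaining alkene ends at C7=C11. Peroxide reduction and two acylations would finish.
- For it: both missing oxygens and the tetrasubstituted alkene arrive in one operation. On this point it is stronger than the chosen route, which spends separate steps on C8 and on a purpose-built C13 unit.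
- Against it:
  - It is an end-game, not a ring synthesis. A2 already contains the ten-membered ring, both epoxides and C6, so the hard part is only moved.
  - The diene of A2 is conjugated to the lactone carbonyl and is a poor partner for electrophilic singlet oxygen, so ene reactions at C9–H or C6–H can compete.
  - The C8 configuration would depend on which face the flexible ring exposes.
  - A1 has H6 γ to the carbonyl and H8 on a peroxide carbon, so base-induced peroxide cleavage to a C8 ketone is a threat.
- Comparison: the chosen strategy sets C8 as an equatorial substituent on a chair and solves the ring problem in the same plan. It gives up the brevity of the double oxygenation.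

**Alternative 2: B-alkyl Suzuki–Miyaura macrocyclisation at C3–C4.**
- Disconnection: the C3–C4 bond of the E,E-dienolide A3 is cut, back to the open-chain A4, which carries a terminal C2=C3 alkene conjugated to C1=C10 and a C4 alkenyl iodide. Both epoxides are added after ring closure.
- Forward key step: 9-BBN hydroborates the terminal alkene at C3 and a palladium catalyst couples the alkylborane with the alkenyl iodide, closing the ten-membered ring.
- For it: it is convergent, both trisubstituted alkenes are made with defined geometry from acyclic pieces, and the esters are already in place. In convergence and step count on paper it is stronger than the chosen route.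
- Against it:
  - A ten-membered ring with two E alkenes must be closed against strain and entropy, at high dilution, late, on a fully functionalised substrate.
  - Zerovalent palladium ionises the allylic C13 acetate of A4, which is further activated by the lactone.
  - The carbonate base meets the γ-hydrogen at C6, now also allylic to C4=C5.
  - Hydroboration must select one alkene of a 1,3-diene in the presence of a tiglate and a butenolide.
  - Two epoxidations must then both find the correct faces.
- Comparison: the chosen strategy forms the ring by cleaving a bond, so there is no ring-closure penalty. The alkene geometry is fixed stereoelectronically, and one epoxide is made by displacement rather than by face selection. It pays with a longer linear sequence.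

**Alternative 3: [2,3]-Wittig contraction of a thirteen-membered allylic ether.**
- Disconnection: the C6–C7 bond of the ten-membered C6 alcohol A5 is cut and O6 is reconnected to C13, giving the thirteen-membered α-stannyl allyl ether A6. A6 is drawn with a ring-trans C7=C11; which alkene geometry and which C6 epimer deliver the required C6/C7 pair is itself open.
- Forward key step: tin–lithium exchange at C6 with n-BuLi, then a [2,3] shift that forms C6–C7, breaks O–C13 and contracts the ring.
- For it: a thirteen-membered ether is easier to close than a ten-membered carbocycle, the rearrangement runs at low temperature without a sensitive ketone, and it gives the E,E-diene directly. In mildness of the ring-forming event it is stronger than the chosen route.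
- Against it:
  - A5 is mismatched to this target: it has an sp3 C7–H and a C11=C13 methylene, whereas the target needs C7=C11 and oxygen on C13. The C7 stereocentre is made only to be destroyed, and a transposition with oxidation has to follow.
  - The C6/C7 outcome rests on a macrocyclic transition state and on an enantiopure stannane.
  - Both epoxides still depend on face selection.
- Comparison: the chosen strategy carries the complete C7=C11(C12)(C13) unit, with the right geometry and differentiated oxygens, unchanged through the ring-forming step.

Key step: step 14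

Assumption: compounds 1, 10, 11 and 25 are bought; positions follow the germacrane/eudesmane skeleton (C14 on C10, C15 on C4, C12 and C13 on C11), and in the decalins β is the face of the C10 methyl.

## Route

Step 1
Reactants: 1 (R)-Wieland–Miescher ketone
Product: 2 4-methylene dienedione (exocyclic C4=C15; C5=C6; ketones at C1 and C7)
Conditions: CH2(OEt)2, POCl3, NaOAc, CHCl3, reflux
Reagents that add atoms: diethoxymethane CCOCOCC
Why: Acid-mediated formation of the extended ethoxy dienol ether toward C4, attack of an ethoxymethyl cation at this γ-carbon and loss of ethanol give the cross-conjugated methylene enone (direct γ-methylenation, known for steroidal 4-en-3-ones). The C1 ketone, flanked by the quaternary C10, should stay out of the reaction as ring D ketones do in that series; no stereocentre is formed.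

Step 2
Reactants: 2 4-methylene dienedione
Product: 3 C4 spiro-epoxide (oxirane oxygen α; C15 β)
Conditions: dimethyldioxirane, acetone, 0 °C
Reagents that add atoms: dimethyldioxirane CC1(C)OO1
Why: The dioxirane epoxidises the terminal, least deactivated alkene of the dienone and does not cause Baeyer–Villiger oxidation of the C1 ketone. Oxygen is delivered to the α face of C4 because the β lobe is 1,3-syn-axial to the C10 methyl; this sets C4.

Step 3
Reactants: 3 C4 spiro-epoxide
Product: 4 1β 4α 7β-triol with 4β-methyl (expected major C7 epimer)
Conditions: LiAlH4, THF, 0 °C to rt; aq. NaOH work-up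
Reagents that add atoms: none
Why: Hydride reduces both ketones: C1 by axial attack anti to the adjacent axial methyl, giving the equatorial 1β-alcohol, and C7 by 1,2-addition. It also opens the spiro-epoxide by SN2 at the primary C15, which becomes the C4 methyl while the oxygen from step 2 remains as the tertiary 4α-alcohol. The C7 configuration is irrelevant because step 4 removes it.

Step 4
Reactants: 4 triol
Product: 5 1β 4α-dihydroxy enone (C5=C6–C7=O)
Conditions: MnO2, CH2Cl2, rt
Reagents that add atoms: none
Why: MnO2 oxidises only the allylic C7 alcohol; the saturated secondary C1 alcohol and the tertiary C4 alcohol are left.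

Step 5
Reactants: 5 dihydroxy enone
Product: 6 1β-mesylate
Conditions: MsCl, Et3N, CH2Cl2, 0 °C
Reagents that add atoms: methanesulfonyl chloride CS(=O)(=O)Cl
Why: Sulfonylation takes the only secondary hydroxyl (equatorial C1–OH); the tertiary C4 hydroxyl is not esterified at 0 °C.

Step 6
Reactants: 6 1β-mesylate
Product: 7 8α-acetoxy enone
Conditions: Mn(OAc)3, benzene, reflux
Reagents that add atoms: manganese triacetate CC(=O)[O-].CC(=O)[O-].CC(=O)[O-].[Mn+3]
Why: α′-Acetoxylation of an enone through its manganese enolate can only occur at C8, since C6 is vinylic and C4 quaternary. The acetate enters anti to the 1,3-syn-axial C10 methyl and, being α to the ketone, can equilibrate to the same equatorial 8α position.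

Step 7
Reactants: 7 8α-acetoxy enone
Product: 9 4α 5α 6α-triol ketone (8α-OAc; 1β-OMs), via osmate ester 8 (not isolated)
Conditions: OsO4, TMEDA, CH2Cl2, −78 °C; then aq. NaHSO3, THF, rt
Reagents that add atoms: osmium tetroxide O=[Os](=O)(=O)=O (two oxygens stay in 9; osmium and TMEDA CN(C)CCN(C)C stay only in 8)
Why: Stoichiometric OsO4·TMEDA adds to the hindered enone alkene in a [3+2] sense from the α face. That face is anti to the C10 and C4 methyls and is also the face to which the 4α-hydroxyl hydrogen-bonds the reagent, so C5–OH and C6–OH are both α. Reductive hydrolysis of 8 releases the triol.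

Step 8
Reactants: 10 trimethyl 2-phosphonoacrylate; 11 4-methoxybenzyl alcohol
Product: 12 methyl 2-(dimethoxyphosphoryl)-3-[(4-methoxybenzyl)oxy]propanoate (racemic)
Conditions: NaH (cat.), THF, 0 °C to rt
Reagents that add atoms: none
Why: Alkoxide-catalysed oxa-Michael addition to the doubly activated acrylate; the new stereocentre is racemic and is erased in step 11.

Step 9
Reactants: 12 phosphono ester
Product: 13 2-(dimethoxyphosphoryl)-3-[(4-methoxybenzyl)oxy]propanoic acid (racemic)
Conditions: LiOH, THF/H2O, 0 °C; then aq. HCl
Reagents that add atoms: lithium hydroxide [Li+].[OH-]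
Why: Saponification of the carboxylic methyl ester is much faster than cleavage of the phosphonate methyl esters; the reaction is kept cold to suppress retro-Michael loss of the benzyl alcohol.

Step 10
Reactants: 9 triol ketone; 13 phosphono acid
Product: 14 C6 phosphonoacyl ester (both epimers at the phosphonate carbon)
Conditions: DCC, DMAP (cat.), CH2Cl2, 0 °C to rt
Reagents that add atoms: none
Why: Steglich esterification acylates the only secondary hydroxyl (C6); the tertiary C4 and C5 hydroxyls are inert. Tethering the C12–C11–C13 unit to O6 guarantees that C12, not C13, becomes the lactone carbonyl.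

Step 11
Reactants: 14 C6 phosphonoacyl ester
Product: 15 butenolide (6α 12-olide; C7=C11; C13–OPMB; 8α-OAc; 1β-OMs)
Conditions: LiCl, i-Pr2NEt, MeCN, rt
Reagents that add atoms: none
Why: Intramolecular Horner–Wadsworth–Emmons olefination under LiCl/amine conditions closes the five-membered lactone onto the C7 ketone and creates the tetrasubstituted C7=C11 alkene, with geometry fixed by the ring (C12 cis to C6, C13 cis to C8). The stabilised phosphonate carbanion tolerates its β-alkoxy group, and the weak base leaves the mesylate and the C5 carbinol alone.

Step 12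
Reactants: 15 butenolide
Product: 16 pentaol (4α 5α 6α 8α 12-OH; C13–OPMB; 1β-OMs)
Conditions: i-Bu2AlH, CH2Cl2, −78 to 0 °C; aq. potassium sodium tartrate
Reagents that add atoms: none
Why: i-Bu2AlH reduces the butenolide by 1,2-addition to the cis ene-1,4-diol (C6–OH, C12–OH) and cleaves the C8 acetate, giving the alcohol oxidation level needed for the base step. The neopentyl mesylate and the benzyl ether are not attacked at low temperature.

Step 13
Reactants: 16 pentaol
Product: 17 tris(triethylsilyl) ether at O6 O8 O12 (free 4α- and 5α-OH; 1β-OMs)
Conditions: Et3SiCl, imidazole, DMAP (cat.), DMF, 0 °C to rt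
Reagents that add atoms: chlorotriethylsilane CC[Si](Cl)(CC)CC
Why: The silyl chloride caps the primary C12 and the secondary C6 and C8 hydroxyls but not the tertiary C4 and C5 hydroxyls, so only the 1,3-diol monomesylate array (C5–OH, C1–OMs) remains reactive.

Step 14
Reactants: 17 tris(triethylsilyl) ether
Product: 18 ten-membered C5 ketone with E C1=C10 alkene
Conditions: KOtBu (1.1 equiv), THF/t-BuOH, 0 °C; aq. NH4Cl
Reagents that add atoms: none
Why: KOtBu converts the tertiary C5 hydroxyl into its alkoxide, in rapid exchange with the C4 alkoxide, which has no leaving group in a 1,3-relationship and is a spectator. The C5–C10 bond is anti-periplanar to the equatorial C1–O bond of the mesylate, so the oxygen lone pair, the breaking ring-fusion bond and the departing sulfonate react in one concerted event that makes C5=O and C1=C10 and forms no σ bond. The closest known reaction type is the Grob fragmentation of trans-decalin 1,3-diol monosulfonates to (E)-cyclodec-5-enones. The ten-membered ring is therefore not closed by a cyclisation: it is uncovered by cutting the bond shared by rings A and B, which avoids the entropic and transannular penalties of a medium-ring closure. No stereocentre is created; C5, C10 and C1 become sp2 and C4, C6 and C8 are untouched. The selectivity that matters is alkene geometry: the axial C10 methyl and the axial H1 are anti in the decalin and end up trans on the alkene, which can only be the E isomer. Simple elimination or substitution should not compete, because an equatorial sulfonate has no anti-periplanar hydrogen and its backside lies inside the ring. About one equivalent of base, the t-BuOH co-solvent, 0 °C and a prompt quench keep the product from enolising toward C6.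

Step 15
Reactants: 18 ten-membered ketone
Product: 19 (5S)-alcohol (4R 5S-diol)
Conditions: Zn(BH4)2, Et2O, −20 °C
Reagents that add atoms: none
Why: Zn(BH4)2 chelates the C4 hydroxyl and the C5 carbonyl. In the chelate the ring chain leaving C3 covers one face, so hydride enters from the side of the C4 methyl (Cram chelate control) and gives the (5S)-alcohol, whose C5–O bond can stand anti to C4–O. The neutral reagent avoids enolisation toward C6.

Step 16
Reactants: 19 (5S)-alcohol
Product: 21 (4R 5R)-4,5-epoxide, via C5 mesylate 20 (not isolated)
Conditions: MsCl, Et3N, CH2Cl2, −10 °C; then K2CO3, MeOH, rt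
Reagents that add atoms: methanesulfonyl chloride CS(=O)(=O)Cl (its atoms stay only in 20)
Why: The secondary C5 hydroxyl is sulfonylated in the presence of the tertiary C4 hydroxyl. Carbonate in methanol then generates the C4 alkoxide, which displaces the mesylate with inversion at C5 (3-exo-tet) to give the trans epoxide. O6 is still silylated and cannot compete.

Step 17
Reactants: 21 4,5-epoxide
Product: 22 epoxy triol (6-OH; 8-OH; 12-OH)
Conditions: Bu4NF, AcOH, THF, 0 °C to rt
Reagents that add atoms: none
Why: Acetic acid-buffered fluoride removes the three triethylsilyl ethers under near-neutral conditions that spare the epoxide, the alkene and the benzyl ether. It should not provoke epoxide migration to O6 or attack of the C12 hydroxyl on C5.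

Step 18
Reactants: 22 epoxy triol
Product: 24 butenolide with free C8 hydroxyl, via lactol 23 (not isolated)
Conditions: TEMPO (cat.), PhI(OAc)2, CH2Cl2, rt
Reagents that add atoms: none
Why: The oxoammonium system oxidises only the primary allylic C12 alcohol. The aldehyde is captured by the cis C6 hydroxyl as lactol 23, which is oxidised on to the lactone; C13 is blocked as its benzyl ether and the secondary C8 alcohol reacts far more slowly.

Step 19
Reactants: 24 butenolide alcohol; 25 tiglic acid
Product: 26 C8 tiglate
Conditions: 2,4,6-trichlorobenzoyl chloride, Et3N, toluene, rt; then 24, DMAP, rt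
Reagents that add atoms: none
Why: Yamaguchi esterification acylates the hindered secondary C8 alcohol with the (E)-acid without isomerising it. It is done while C13 still carries a poor leaving group, so the amine bases cannot start a vinylogous elimination.

Step 20
Reactants: 26 C8 tiglate
Product: 27 C13 alcohol
Conditions: DDQ, CH2Cl2/pH 7 phosphate buffer, 0 °C
Reagents that add atoms: none
Why: Oxidative cleavage of the 4-methoxybenzyl ether by DDQ in buffered wet solvent is neutral and leaves the epoxide, the trisubstituted alkene and both esters untouched.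

Step 21
Reactants: 27 C13 alcohol
Product: 28 C13 acetate
Conditions: Ac2O, pyridine, CH2Cl2, 0 °C
Reagents that add atoms: acetic anhydride CC(=O)OC(C)=O
Why: Acetylation of the primary alcohol under pyridine conditions, mild enough for the now base-sensitive 13-acyloxy butenolide.

Step 22
Reactants: 28 C13 acetate
Product: 29 CNP0251711.1
Conditions: mCPBA, NaHCO3, CH2Cl2, 0 °C
Reagents that add atoms: 3-chloroperbenzoic acid O=C(OO)c1cccc(Cl)c1
Why: The isolated trisubstituted C1=C10 alkene is far more nucleophilic than the tiglate and butenolide alkenes (Prilezhaev epoxidation). In the crossed conformation with both ring methyls on one face the peracid can reach only the outer face of the alkene, which corresponds to the (1R,10R)-epoxide.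

## Compound list

1 | (R)-Wieland–Miescher ketone, (R)-8a-methyl-3,4,8,8a-tetrahydronaphthalene-1,6(2H,7H)-dione | C[C@@]12CCC(=O)C=C1CCCC2=O | starting material
2 | (R)-8a-methyl-4-methylene-3,4,8,8a-tetrahydronaphthalene-1,6(2H,7H)-dione (C4=C15 exocyclic, C5=C6, ketones at C1 and C7) | C[C@@]12CCC(=O)C=C1C(=C)CCC2=O | intermediate
3 | C4 spiro-epoxide of 2 (C4–O–C15 oxirane, oxygen on the α face, C15 on the β face) | C[C@@]12CCC(=O)C=C1[C@@]3(CO3)CCC2=O | intermediate
4 | 4β,10β-dimethyl-Δ5-octalin-1β,4α,7β-triol (expected major C7 epimer; the 7α epimer converges in step 4) | C[C@@]12CC[C@@H](O)C=C1[C@](C)(O)CC[C@H]2O | intermediate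
5 | 1β,4α-dihydroxy-4β,10β-dimethyl-Δ5-octalin-7-one | C[C@@]12CCC(=O)C=C1[C@](C)(O)CC[C@H]2O | intermediate
6 | 4α-hydroxy-1β-(methanesulfonyloxy)-4β,10β-dimethyl-Δ5-octalin-7-one | C[C@@]12CCC(=O)C=C1[C@](C)(O)CC[C@H]2OS(C)(=O)=O | intermediate
7 | 8α-acetoxy-4α-hydroxy-1β-(methanesulfonyloxy)-4β,10β-dimethyl-Δ5-octalin-7-one | C[C@@]12C[C@H](OC(C)=O)C(=O)C=C1[C@](C)(O)CC[C@H]2OS(C)(=O)=O | intermediate
8 | 5α,6α-osmate ester of 7 (glycolate of hexavalent osmium, TMEDA-ligated; not isolated) | CS(=O)(=O)O[C@@H]1CC[C@@](C)(O)[C@]2(O[Os](=O)(=O)O3)[C@@H]3C(=O)[C@@H](OC(C)=O)C[C@@]12C.CN(C)CCN(C)C | intermediate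
9 | 8α-acetoxy-4α,5α,6α-trihydroxy-1β-(methanesulfonyloxy)-4β,10β-dimethyl-trans-decalin-7-one | CS(=O)(=O)O[C@@H]1CC[C@@](C)(O)[C@]2(O)[C@@H](O)C(=O)[C@@H](OC(C)=O)C[C@@]12C | intermediate
10 | trimethyl 2-phosphonoacrylate (methyl 2-(dimethoxyphosphoryl)acrylate) | COC(=O)C(=C)P(=O)(OC)OC | starting material
11 | 4-methoxybenzyl alcohol | COc1ccc(CO)cc1 | starting material
12 | methyl 2-(dimethoxyphosphoryl)-3-[(4-methoxybenzyl)oxy]propanoate (racemic) | COC(=O)C(COCc1ccc(OC)cc1)P(=O)(OC)OC | intermediate
13 | 2-(dimethoxyphosphoryl)-3-[(4-methoxybenzyl)oxy]propanoic acid (racemic) | OC(=O)C(COCc1ccc(OC)cc1)P(=O)(OC)OC | intermediate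
14 | C6 ester of 9 with acid 13 (both epimers at the phosphonate carbon) | CS(=O)(=O)O[C@@H]1CC[C@@](C)(O)[C@]2(O)[C@@H](OC(=O)C(COCc3ccc(OC)cc3)P(=O)(OC)OC)C(=O)[C@@H](OC(C)=O)C[C@@]12C | intermediate
15 | 8α-acetoxy-4α,5α-dihydroxy-1β-(methanesulfonyloxy)-13-[(4-methoxybenzyl)oxy]eudesm-7(11)-en-6α,12-olide | CS(=O)(=O)O[C@@H]1CC[C@@](C)(O)[C@]2(O)[C@H]3OC(=O)C(COCc4ccc(OC)cc4)=C3[C@@H](OC(C)=O)C[C@@]12C | intermediate
16 | 1β-(methanesulfonyloxy)-13-[(4-methoxybenzyl)oxy]eudesm-7(11)-ene-4α,5α,6α,8α,12-pentaol (C12 cis to C6) | CS(=O)(=O)O[C@@H]1CC[C@@](C)(O)[C@]2(O)[C@@H](O)/C(=C(\CO)COCc3ccc(OC)cc3)[C@@H](O)C[C@@]12C | intermediate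
17 | 6α,8α,12-tris(triethylsilyl) ether of 16 (fragmentation precursor: free 4α- and 5α-hydroxyls, 1β-mesylate) | CS(=O)(=O)O[C@@H]1CC[C@@](C)(O)[C@]2(O)[C@@H](O[Si](CC)(CC)CC)/C(=C(\CO[Si](CC)(CC)CC)COCc3ccc(OC)cc3)[C@@H](O[Si](CC)(CC)CC)C[C@@]12C | intermediate
18 | (4R,6S,8S,1(10)E)-4-hydroxy-13-[(4-methoxybenzyl)oxy]-6,8,12-tris(triethylsilyloxy)germacra-1(10),7(11)-dien-5-one | CC[Si](CC)(CC)O[C@H]1C/C(C)=C/CC[C@@](C)(O)C(=O)[C@@H](O[Si](CC)(CC)CC)/C1=C(\CO[Si](CC)(CC)CC)COCc2ccc(OC)cc2 | intermediate
19 | (4R,5S,6S,8S)-4,5-diol from reduction of 18 | CC[Si](CC)(CC)O[C@H]1C/C(C)=C/CC[C@@](C)(O)[C@@H](O)[C@@H](O[Si](CC)(CC)CC)/C1=C(\CO[Si](CC)(CC)CC)COCc2ccc(OC)cc2 | intermediate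
20 | C5 methanesulfonate of 19 (not isolated) | CC[Si](CC)(CC)O[C@H]1C/C(C)=C/CC[C@@](C)(O)[C@@H](OS(C)(=O)=O)[C@@H](O[Si](CC)(CC)CC)/C1=C(\CO[Si](CC)(CC)CC)COCc2ccc(OC)cc2 | intermediate
21 | (4R,5R,6S,8S)-4,5-epoxy-13-[(4-methoxybenzyl)oxy]-6,8,12-tris(triethylsilyloxy)germacra-1(10),7(11)-diene | CC[Si](CC)(CC)O[C@H]1C/C(C)=C/CC[C@@]2(C)O[C@@H]2[C@@H](O[Si](CC)(CC)CC)/C1=C(\CO[Si](CC)(CC)CC)COCc3ccc(OC)cc3 | intermediate
22 | (4R,5R,6S,8S)-4,5-epoxy-13-[(4-methoxybenzyl)oxy]germacra-1(10),7(11)-diene-6,8,12-triol | O[C@H]1C/C(C)=C/CC[C@@]2(C)O[C@@H]2[C@@H](O)/C1=C(\CO)COCc3ccc(OC)cc3 | intermediate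
23 | 6,12-lactol of 22 (both anomers; not isolated) | O[C@H]1C/C(C)=C/CC[C@@]2(C)O[C@@H]2[C@H]2OC(O)C(COCc3ccc(OC)cc3)=C12 | intermediate
24 | (4R,5R,6S,8S)-4,5-epoxy-8-hydroxy-13-[(4-methoxybenzyl)oxy]germacra-1(10),7(11)-dien-6,12-olide | O[C@H]1C/C(C)=C/CC[C@@]2(C)O[C@@H]2[C@H]2OC(=O)C(COCc3ccc(OC)cc3)=C12 | intermediate
25 | tiglic acid, (E)-2-methylbut-2-enoic acid | C/C=C(\C)C(=O)O | starting material
26 | 8-O-tigloyl ester of 24 | C/C=C(\C)C(=O)O[C@H]1C/C(C)=C/CC[C@@]2(C)O[C@@H]2[C@H]2OC(=O)C(COCc3ccc(OC)cc3)=C12 | intermediate
27 | 13-hydroxy-8-O-tigloyl-4,5-epoxygermacra-1(10),7(11)-dien-6,12-olide | C/C=C(\C)C(=O)O[C@H]1C/C(C)=C/CC[C@@]2(C)O[C@@H]2[C@H]2OC(=O)C(CO)=C12 | intermediate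
28 | 13-acetoxy-8-O-tigloyl-4,5-epoxygermacra-1(10),7(11)-dien-6,12-olide | C/C=C(\C)C(=O)O[C@H]1C/C(C)=C/CC[C@@]2(C)O[C@@H]2[C@H]2OC(=O)C(COC(C)=O)=C12 | intermediate
29 | CNP0251711.1, (1R,4R,5R,6S,8S,10R)-13-acetoxy-1,10:4,5-diepoxy-8-tigloyloxygermacr-7(11)-en-6,12-olide | C/C=C(\C)C(=O)O[C@H]1C[C@@]2(C)O[C@@H]2CC[C@@]2(C)O[C@@H]2[C@H]2OC(=O)C(COC(C)=O)=C12 | target

## Step count and least certain steps

Total: 22 steps. Longest linear sequence: 20 steps from 1 (steps 1–7 and 10–22); steps 8–9 prepare acid 13.

**Step 14 (key step).**
- What may go wrong: enolisation of the new ketone toward C6 while alkoxide is still present (loss of the C6 configuration, or migration of C7=C11 into conjugation); base-induced α-ketol shift of the C4 hydroxy ketone; transient silyl transfer from O6 to the C5 alkoxide slowing the fragmentation.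
- Fallback, from 17 to 19: the fragmentation is run with NaBH4 already in the flask (KOtBu, NaBH4, t-BuOH/THF, 0 °C), so the ketone is reduced as soon as it is unmasked and never sits in base. The C5 configuration is then set without zinc chelation and would have to be verified. No compound outside the list is needed.

**Step 15.**
- What may go wrong: hydride delivery to the other carbonyl face if zinc chelation is incomplete or the ring reacts through another conformer.
- Fallback, from 18 to 21: the unwanted (4R,5R)-diol F1 has the relative configuration from which an epoxide synthesis with net retention gives the same epoxide. Trimethyl orthoacetate with a trace of pyridinium tosylate gives the cyclic orthoacetate F2. Acetyl bromide opens the derived acetoxonium ion at the secondary carbon with inversion, giving the C4 acetate C5 bromide F3. K2CO3 in methanol cleaves the acetate, and the C4 alkoxide displaces bromide with a second inversion to give 21.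

**Step 16.**
- What may go wrong: slow sulfonylation of the congested C5 hydroxyl; E2 loss of the mesylate toward C6; methanolysis of a silyl ether during the carbonate treatment.
- Fallback, from 19 to 21: direct cyclodehydration under Mitsunobu conditions (PPh3, diisopropyl azodicarboxylate, toluene). The secondary C5 oxygen is activated as an oxyphosphonium ion and displaced by the tertiary C4 hydroxyl with inversion, with no sulfonate ester and no base. No new compound is needed.

**Step 22.**
- What may go wrong: poor facial selectivity if the alkene reacts through the conformer with the C10 methyl on the face opposite to the C4 methyl; acid-induced transannular opening of the 4,5-epoxide by the benzoic acid formed.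
- Fallback, from 26 to 29: substrate control is replaced by reagent control one stage earlier, while C13 is still an ether. Shi epoxidation of 26 (D-fructose-derived ketone catalyst, KHSO5, buffered MeCN/dimethoxymethane/H2O, 0 °C), whose spiro transition state favours the (R,R)-epoxide of an E-trisubstituted alkene, gives the 1,10-epoxide F4. DDQ then gives the C13 alcohol F5, and Ac2O/pyridine gives 29.

**Step 11.**
- What may go wrong: β-elimination of 4-methoxybenzyl oxide from the phosphonate carbanion; base-triggered retro-aldol cleavage or premature fragmentation at the C5 carbinol before the olefination closes.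
- Fallback, from 9 to 15: the phosphonate is replaced by a malonate, which is more acidic and has no β-leaving group.
  - Mono-tert-butyl malonate is coupled to O6 (DCC, DMAP) to give the mixed malonate F6.
  - Piperidinium acetate effects intramolecular Knoevenagel condensation onto the C7 ketone, giving the butenolide tert-butyl ester F7.
  - CF3CO2H in CH2Cl2 frees the C13 acid F8.
  - BH3·SMe2 reduces the carboxylic acid in preference to the lactone and the acetate, giving the 13-hydroxymethyl butenolide F9.
  - 4-Methoxybenzyl trichloroacetimidate with catalytic camphorsulfonic acid then gives 15.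

## Further compounds

F0 | step 14 | none | none
F1 | step 15 | (4R,5R,6S,8S)-4,5-diol, C5 epimer of 19 | CC[Si](CC)(CC)O[C@H]1C/C(C)=C/CC[C@@](C)(O)[C@H](O)[C@@H](O[Si](CC)(CC)CC)/C1=C(\CO[Si](CC)(CC)CC)COCc2ccc(OC)cc2
F2 | step 15 | cyclic 4,5-orthoacetate (2-methoxy-2-methyl-1,3-dioxolane) of F1 | CC[Si](CC)(CC)O[C@H]1C/C(C)=C/CC[C@@]2(C)OC(C)(OC)O[C@@H]2[C@@H](O[Si](CC)(CC)CC)/C1=C(\CO[Si](CC)(CC)CC)COCc3ccc(OC)cc3
F3 | step 15 | C4 acetate C5 bromide (bromide inverted at C5) | CC[Si](CC)(CC)O[C@H]1C/C(C)=C/CC[C@@](C)(OC(C)=O)[C@@H](Br)[C@@H](O[Si](CC)(CC)CC)/C1=C(\CO[Si](CC)(CC)CC)COCc2ccc(OC)cc2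
F0 | step 16 | none | none
F4 | step 22 | (1R,10R)-1,10-epoxide of 26 | C/C=C(\C)C(=O)O[C@H]1C[C@@]2(C)O[C@@H]2CC[C@@]2(C)O[C@@H]2[C@H]2OC(=O)C(COCc3ccc(OC)cc3)=C12
F5 | step 22 | (1R,10R)-1,10-epoxide of 27 (C13 alcohol) | C/C=C(\C)C(=O)O[C@H]1C[C@@]2(C)O[C@@H]2CC[C@@]2(C)O[C@@H]2[C@H]2OC(=O)C(CO)=C12
F6 | step 11 | C6 tert-butyl malonate mixed ester of 9 | CS(=O)(=O)O[C@@H]1CC[C@@](C)(O)[C@]2(O)[C@@H](OC(=O)CC(=O)OC(C)(C)C)C(=O)[C@@H](OC(C)=O)C[C@@]12C
F7 | step 11 | butenolide with C13 as tert-butyl ester | CS(=O)(=O)O[C@@H]1CC[C@@](C)(O)[C@]2(O)[C@H]3OC(=O)C(C(=O)OC(C)(C)C)=C3[C@@H](OC(C)=O)C[C@@]12C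
F8 | step 11 | butenolide with C13 as carboxylic acid | CS(=O)(=O)O[C@@H]1CC[C@@](C)(O)[C@]2(O)[C@H]3OC(=O)C(C(O)=O)=C3[C@@H](OC(C)=O)C[C@@]12C
F9 | step 11 | 13-hydroxymethyl butenolide | CS(=O)(=O)O[C@@H]1CC[C@@](C)(O)[C@]2(O)[C@H]3OC(=O)C(CO)=C3[C@@H](OC(C)=O)C[C@@]12C
A1 | alternative 1 | C8–O–O–C13 endoperoxide of the diepoxy butenolide | O1[C@H]2C[C@@]3(C)O[C@@H]3CC[C@@]3(C)O[C@@H]3[C@H]3OC(=O)C(CO1)=C23
A2 | alternative 1 | diepoxy lactone with C7=C8 and C11=C13 (s-cis diene) | C=C1C(=O)O[C@H]2C1=CC[C@@]3(C)O[C@@H]3CC[C@@]3(C)O[C@@H]32
A3 | alternative 2 | E,E-germacradienolide lacking the two epoxide oxygens | C/C=C(\C)C(=O)O[C@H]1C/C(C)=C/CC/C(C)=C/[C@H]2OC(=O)C(COC(C)=O)=C12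
A4 | alternative 2 | open-chain precursor with terminal C2=C3 alkene and C4 alkenyl iodide | C=C/C=C(\C)C[C@H](OC(=O)/C(C)=C/C)C1=C(COC(C)=O)C(=O)O[C@@H]1/C=C(\C)I
A5 | alternative 3 | ten-membered C6 alcohol with C7 propenyl unit | CC(C)(C)[Si](C)(C)O[C@H]1C/C(C)=C/CC/C(C)=C/[C@@H](O)[C@@H]1C(=C)COCc1ccc(OC)cc1
A6 | alternative 3 | thirteen-membered α-stannyl allyl ether (ring-trans C7=C11 drawn) | CCCC[Sn](CCCC)(CCCC)[C@H]1OC/C(COCc2ccc(OC)cc2)=C/[C@@H](O[Si](C)(C)C(C)(C)C)C/C(C)=C/CC/C(C)=C/1
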